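Germacrane numbering is used (ring C1–C10; C11, C12, C13 on C7). Everything rests on inserting CO2 between C11 and C6: the lactone carbonyl C12 and the ring oxygen arrive as one molecule of CO2. The precursor is the complete (1(10)Z,4E)-cyclodecadiene bearing a 1-bromovinyl group on C7 and an inverted 6β-chloride, activated by the adjacent C4=C5 olefin. Bromine–lithium exchange, carboxylation at C11 and in-flask SN2 displacement of the allylic chloride by the new carboxylate close the α-methylene-γ-butyrolactone ring in one operation, with inversion to the trans-fused 12,6-olide. The carbocycle comes from an indium Barbier coupling and a Nozaki–Hiyama–Kishi macrocyclisation.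

Key step: step 17

Remark: C14 is the methyl on C10 and C15 the methyl on C4; α/β refer to the usual germacranolide drawing (H-7 α); the ligand antipode in step 19 is assumed to be the one that delivers the (R)-epoxide.

**Route**

Step 1
Reactants: 1 geranyl acetate
Product: 2 (2E)-3-methyl-6-oxohex-2-en-1-yl acetate
Conditions: O3, CH2Cl2/pyridine, −78 °C; then Me2S
Reagents that add atoms: ozone, [O-][O+]=O
Why: Chemoselective ozonolysis should cleave only the electron-rich 6,7-olefin, the 2,3-olefin being deactivated by the allylic acetate.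

Step 2
Reactants: 2 (2E)-3-methyl-6-oxohex-2-en-1-yl acetate
Product: 3 (2E,6Z)-7-iodo-3-methylocta-2,6-dien-1-yl acetate
Conditions: EtPPh3Br, n-BuLi, THF, 0 °C; I2, −78 °C; NaN(SiMe3)2, −20 °C; then 2, −78 °C
Reagents that add atoms: ethyltriphenylphosphonium bromide, CC[P+](c1ccccc1)(c1ccccc1)c1ccccc1.[Br-]; iodine, II
Why: Stork–Zhao olefination with the α-iodoethylidene ylide passes through the kinetic cis-oxaphosphetane and should give the (Z)-2-iodoalkene, which later fixes the 1(10)Z geometry.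

Step 3
Reactants: 3 (2E,6Z)-7-iodo-3-methylocta-2,6-dien-1-yl acetate
Product: 4 (2E,6Z)-7-iodo-3-methylocta-2,6-dien-1-ol
Conditions: K2CO3, MeOH, 0 °C
Reagents that add atoms: none
Why: Base-catalysed transesterification removes the acetate without touching the vinyl iodide.

Step 4
Reactants: 4 (2E,6Z)-7-iodo-3-methylocta-2,6-dien-1-ol
Product: 5 (2E,6Z)-7-iodo-3-methylocta-2,6-dienal
Conditions: MnO2, CH2Cl2, rt
Reagents that add atoms: none
Why: Allylic oxidation with MnO2 should give the enal with the 2E geometry retained.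

Step 5
Reactants: 6 (4R)-2,2-dimethyl-1,3-dioxolane-4-carbaldehyde
Product: 7 ethyl (2Z)-2-bromo-3-[(4S)-2,2-dimethyl-1,3-dioxolan-4-yl]prop-2-enoate
Conditions: Ph3P=C(Br)CO2Et, CH2Cl2, 0 °C to rt
Reagents that add atoms: ethyl 2-bromo-2-(triphenyl-λ5-phosphanylidene)acetate, CCOC(=O)C(Br)=P(c1ccccc1)(c1ccccc1)c1ccccc1
Why: Wittig olefination with the stabilised bromo ylide places the ester trans to the dioxolane (2Z) under neutral conditions that do not epimerise the α-alkoxy aldehyde; the C8 stereocentre comes from the chiral pool.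

Step 6
Reactants: 7 ethyl (2Z)-2-bromo-3-[(4S)-2,2-dimethyl-1,3-dioxolan-4-yl]prop-2-enoate
Product: 8 (2Z)-2-bromo-3-[(4S)-2,2-dimethyl-1,3-dioxolan-4-yl]prop-2-en-1-ol
Conditions: i-Bu2AlH, CH2Cl2, −78 °C
Reagents that add atoms: none
Why: 1,2-Reduction of the enoate with i-Bu2AlH gives the allylic alcohol and leaves the vinylic bromide intact.

Step 7
Reactants: 8 (2Z)-2-bromo-3-[(4S)-2,2-dimethyl-1,3-dioxolan-4-yl]prop-2-en-1-ol
Product: 9 (4S)-4-[(1Z)-2,3-dibromoprop-1-en-1-yl]-2,2-dimethyl-1,3-dioxolane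
Conditions: CBr4, PPh3, CH2Cl2, 0 °C
Reagents that add atoms: carbon tetrabromide, BrC(Br)(Br)Br
Why: Appel bromination of the primary allylic alcohol is neutral and tolerates the acetonide.

Step 8
Reactants: 5 (2E,6Z)-7-iodo-3-methylocta-2,6-dienal; 9 (4S)-4-[(1Z)-2,3-dibromoprop-1-en-1-yl]-2,2-dimethyl-1,3-dioxolane
Product: 10 (3S,4R,5E,9Z)-2-bromo-3-[(4S)-2,2-dimethyl-1,3-dioxolan-4-yl]-10-iodo-6-methylundeca-1,5,9-trien-4-ol
Conditions: In powder, THF/H2O (1:1), rt
Reagents that add atoms: none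
Why: Indium Barbier allylation by γ-attack through a Zimmerman–Traxler chair should give the anti C6-OH/C7 relationship, and with H-8 eclipsing the olefin (allylic strain against bromine) the aldehyde should approach anti to the C8–C9 bond, setting 6R and 7S; the vinyl iodide is inert to indium metal.

Step 9
Reactants: 10 (3S,4R,5E,9Z)-2-bromo-3-[(4S)-2,2-dimethyl-1,3-dioxolan-4-yl]-10-iodo-6-methylundeca-1,5,9-trien-4-ol
Product: 11 (4S)-4-{(3S,4R,5E,9Z)-2-bromo-10-iodo-4-[(4-methoxyphenyl)methoxy]-6-methylundeca-1,5,9-trien-3-yl}-2,2-dimethyl-1,3-dioxolane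
Conditions: NaH, 4-methoxybenzyl chloride, Bu4NI (cat.), DMF, 0 °C to rt
Reagents that add atoms: 4-methoxybenzyl chloride, COc1ccc(CCl)cc1
Why: Williamson etherification masks the C6 hydroxyl with a group that can later be removed oxidatively beside silyl ethers.

Step 10
Reactants: 11 (4S)-4-{(3S,4R,5E,9Z)-2-bromo-10-iodo-4-[(4-methoxyphenyl)methoxy]-6-methylundeca-1,5,9-trien-3-yl}-2,2-dimethyl-1,3-dioxolane
Product: 12 (2S,3R,4R,5E,9Z)-3-(1-bromoethenyl)-10-iodo-4-[(4-methoxyphenyl)methoxy]-6-methylundeca-5,9-diene-1,2-diol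
Conditions: AcOH/H2O (4:1), 40 °C
Reagents that add atoms: none
Why: Mild acid hydrolysis opens the terminal acetonide while the allylic 4-methoxybenzyl ether survives.

Step 11
Reactants: 12 (2S,3R,4R,5E,9Z)-3-(1-bromoethenyl)-10-iodo-4-[(4-methoxyphenyl)methoxy]-6-methylundeca-5,9-diene-1,2-diol
Product: 13 (2Z,6E,8R,9S,10S)-9-(1-bromoethenyl)-2-iodo-8-[(4-methoxyphenyl)methoxy]-6-methyl-10,11-bis[(triethylsilyl)oxy]undeca-2,6-diene
Conditions: Et3SiCl, imidazole, DMF, 0 °C to rt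
Reagents that add atoms: chlorotriethylsilane, CC[Si](Cl)(CC)CC
Why: Exhaustive silylation prepares the diol for selective oxidation of its primary position.

Step 12
Reactants: 13 (2Z,6E,8R,9S,10S)-9-(1-bromoethenyl)-2-iodo-8-[(4-methoxyphenyl)methoxy]-6-methyl-10,11-bis[(triethylsilyl)oxy]undeca-2,6-diene
Product: 14 (2S,3S,4R,5E,9Z)-3-(1-bromoethenyl)-10-iodo-4-[(4-methoxyphenyl)methoxy]-6-methyl-2-[(triethylsilyl)oxy]undeca-5,9-dienal
Conditions: (COCl)2, DMSO, CH2Cl2, −78 to −30 °C; then Et3N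
Reagents that add atoms: none
Why: Under Swern conditions the primary triethylsilyl ether is cleaved and oxidised directly to the aldehyde while the more hindered secondary one stays, so C8 and C9 are differentiated in one step.

Step 13
Reactants: 14 (2S,3S,4R,5E,9Z)-3-(1-bromoethenyl)-10-iodo-4-[(4-methoxyphenyl)methoxy]-6-methyl-2-[(triethylsilyl)oxy]undeca-5,9-dienal
Product: 15 (1(10)Z,4E,6R,7S,8S,9R)-11-bromo-6-[(4-methoxybenzyl)oxy]-8-[(triethylsilyl)oxy]-12-norgermacra-1(10),4,11(13)-trien-9-ol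
Conditions: CrCl2 (excess), NiCl2 (1 mol %), DMSO/THF, rt, 2 mM, slow addition
Reagents that add atoms: none
Why: Nozaki–Hiyama–Kishi macrocyclisation: zerovalent nickel inserts into the vinylic C–I bond far faster than into the 1,1-disubstituted C–Br bond, the alkenyl group passes to trivalent chromium and adds to the aldehyde with retention of the Z geometry, and Felkin–Anh approach anti to the C8 silyloxy group should give the 8,9-anti (9R) alcohol.

Step 14
Reactants: 15 (1(10)Z,4E,6R,7S,8S,9R)-11-bromo-6-[(4-methoxybenzyl)oxy]-8-[(triethylsilyl)oxy]-12-norgermacra-1(10),4,11(13)-trien-9-ol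
Product: 16 (1(10)Z,4E,6R,7S,8S,9R)-11-bromo-9-[(tert-butyldimethylsilyl)oxy]-6-[(4-methoxybenzyl)oxy]-8-[(triethylsilyl)oxy]-12-norgermacra-1(10),4,11(13)-triene
Conditions: t-BuMe2SiOTf, 2,6-lutidine, CH2Cl2, −78 °C
Reagents that add atoms: tert-butyldimethylsilyl trifluoromethanesulfonate, CC(C)(C)[Si](C)(C)OS(=O)(=O)C(F)(F)F
Why: Silylation with the triflate protects the hindered allylic C9 hydroxyl with a group that outlasts the triethylsilyl ether at C8.

Step 15
Reactants: 16 (1(10)Z,4E,6R,7S,8S,9R)-11-bromo-9-[(tert-butyldimethylsilyl)oxy]-6-[(4-methoxybenzyl)oxy]-8-[(triethylsilyl)oxy]-12-norgermacra-1(10),4,11(13)-triene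
Product: 17 (1(10)Z,4E,6R,7S,8S,9R)-11-bromo-9-[(tert-butyldimethylsilyl)oxy]-8-[(triethylsilyl)oxy]-12-norgermacra-1(10),4,11(13)-trien-6-ol
Conditions: DDQ, CH2Cl2/pH 7 buffer, 0 °C
Reagents that add atoms: none
Why: Oxidative cleavage of the 4-methoxybenzyl ether frees only the C6 hydroxyl and leaves both silyl ethers and the olefins untouched.

Step 16
Reactants: 17 (1(10)Z,4E,6R,7S,8S,9R)-11-bromo-9-[(tert-butyldimethylsilyl)oxy]-8-[(triethylsilyl)oxy]-12-norgermacra-1(10),4,11(13)-trien-6-ol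
Product: 18 (1(10)Z,4E,6S,7R,8S,9R)-11-bromo-9-[(tert-butyldimethylsilyl)oxy]-6-chloro-8-[(triethylsilyl)oxy]-12-norgermacra-1(10),4,11(13)-triene
Conditions: Cl3CC(O)CCl3, PPh3, CH2Cl2, −20 to 0 °C
Reagents that add atoms: hexachloroacetone, ClC(Cl)(Cl)C(=O)C(Cl)(Cl)Cl
Why: Appel-type chlorination with hexachloroacetone/PPh3 displaces the alkoxyphosphonium by chloride in an SN2 sense, so the 6α-alcohol should give the 6β-chloride (6S) without allylic transposition.

Step 17
Reactants: 18 (1(10)Z,4E,6S,7R,8S,9R)-11-bromo-9-[(tert-butyldimethylsilyl)oxy]-6-chloro-8-[(triethylsilyl)oxy]-12-norgermacra-1(10),4,11(13)-triene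
Product: 21 (1(10)Z,4E,6R,7S,8S,9R)-9-[(tert-butyldimethylsilyl)oxy]-8-[(triethylsilyl)oxy]germacra-1(10),4,11(13)-trien-12,6-olide, via alkenyllithium 19 (not isolated), via lithium carboxylate 20 (not isolated)
Conditions: t-BuLi (2.1 equiv), THF/Et2O/pentane, −105 °C, 2 min; CO2 (g), −105 to −40 °C; then DMPU, 50 °C
Reagents that add atoms: carbon dioxide, O=C=O
Why: tert-Butyllithium exchanges the vinylic bromide at −105 °C much faster than it attacks the secondary allylic chloride, giving alkenyllithium 19, which CO2 carboxylates at C11 to lithium acrylate 20 (C11–C12 bond). On warming with DMPU the carboxylate oxygen displaces the C6 chloride intramolecularly (O–C6 bond) in a 5-exo-tet SN2 closure of the γ-lactone ring, the chloride being activated by the flanking C4=C5 olefin. The closest known reaction types are the carboxylation of alkenyllithiums with CO2 and the SN2 lactonisation of γ-halo carboxylates. C6 is the only stereocentre formed and is set by stereospecific inversion of the 6β-chloride (6S to 6R), which places the lactone oxygen trans to C11 (trans-fused 12,6-olide); C7, C8 and C9 are untouched. The step needs exchange to outrun alkylation or elimination by the organolithium and SN2 at C6 to outrun SN2′ at C4: the first is secured by temperature and the second by ring size, since attack at C4 would need a seven-membered lactone.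

Step 18
Reactants: 21 (1(10)Z,4E,6R,7S,8S,9R)-9-[(tert-butyldimethylsilyl)oxy]-8-[(triethylsilyl)oxy]germacra-1(10),4,11(13)-trien-12,6-olide
Product: 22 (1(10)Z,4E,6R,7R,8S,9R)-9-[(tert-butyldimethylsilyl)oxy]-8-hydroxygermacra-1(10),4,11(13)-trien-12,6-olide
Conditions: HF·pyridine, pyridine, THF, 0 °C
Reagents that add atoms: none
Why: Buffered fluoride should remove the triethylsilyl ether selectively in the presence of the bulkier tert-butyldimethylsilyl ether.

Step 19
Reactants: 23 3-methylbut-3-en-1-ol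
Product: 24 2-[(2R)-2-methyloxiran-2-yl]ethan-1-ol
Conditions: Zr(OtBu)4 (cat.), chiral bis-hydroxamic acid ligand (cat.), cumene hydroperoxide, DMPU, toluene, 4 Å MS, 0 °C
Reagents that add atoms: cumene hydroperoxide, CC(C)(OO)c1ccccc1
Why: Hydroxyl-directed, bis-hydroxamic-acid-controlled asymmetric epoxidation of the homoallylic alcohol should deliver oxygen to one face of the 1,1-disubstituted olefin and set the (R) quaternary centre.

Step 20
Reactants: 24 2-[(2R)-2-methyloxiran-2-yl]ethan-1-ol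
Product: 25 [(2R)-2-methyloxiran-2-yl]acetic acid
Conditions: TEMPO (cat.), PhI(OAc)2, MeCN/H2O (1:1), 0 °C to rt
Reagents that add atoms: water, O
Why: Nitroxyl-catalysed oxidation takes the primary alcohol through the aldehyde hydrate to the acid under near-neutral conditions that spare the epoxide; the acid is used at once.

Step 21
Reactants: 22 (1(10)Z,4E,6R,7R,8S,9R)-9-[(tert-butyldimethylsilyl)oxy]-8-hydroxygermacra-1(10),4,11(13)-trien-12,6-olide; 25 [(2R)-2-methyloxiran-2-yl]acetic acid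
Product: 26 (1(10)Z,4E,6R,7S,8S,9R)-9-[(tert-butyldimethylsilyl)oxy]-8-{[(2R)-2-methyloxiran-2-yl]acetoxy}germacra-1(10),4,11(13)-trien-12,6-olide
Conditions: DCC, DMAP (cat.), CH2Cl2, −20 to 0 °C
Reagents that add atoms: none
Why: Steglich esterification acylates the only free hydroxyl (C8) under mild conditions, and the low temperature limits base-induced opening of the β,γ-epoxy acyl unit.

Step 22
Reactants: 26 (1(10)Z,4E,6R,7S,8S,9R)-9-[(tert-butyldimethylsilyl)oxy]-8-{[(2R)-2-methyloxiran-2-yl]acetoxy}germacra-1(10),4,11(13)-trien-12,6-olide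
Product: 27 (1(10)Z,4E,6R,7S,8S,9R)-9-hydroxy-8-{[(2R)-2-methyloxiran-2-yl]acetoxy}germacra-1(10),4,11(13)-trien-12,6-olide (CNP0284481.1)
Conditions: HF·pyridine, pyridine, THF, 0 °C to rt
Reagents that add atoms: none
Why: Buffered fluoride desilylation should free the C9 hydroxyl without opening the epoxide, cleaving the ester or adding to the α-methylene lactone.

**Compound list**

1 | geranyl acetate, (2E)-3,7-dimethylocta-2,6-dien-1-yl acetate | CC(=O)OC/C=C(\C)CCC=C(C)C | starting material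
2 | (2E)-3-methyl-6-oxohex-2-en-1-yl acetate | CC(=O)OC/C=C(\C)CCC=O | intermediate
3 | (2E,6Z)-7-iodo-3-methylocta-2,6-dien-1-yl acetate | CC(=O)OC/C=C(\C)CC/C=C(/C)I | intermediate
4 | (2E,6Z)-7-iodo-3-methylocta-2,6-dien-1-ol | OC/C=C(\C)CC/C=C(/C)I | intermediate
5 | (2E,6Z)-7-iodo-3-methylocta-2,6-dienal | O=C/C=C(\C)CC/C=C(/C)I | intermediate
6 | (4R)-2,2-dimethyl-1,3-dioxolane-4-carbaldehyde (D-glyceraldehyde acetonide) | O=C[C@H]1COC(C)(C)O1 | starting material
7 | ethyl (2Z)-2-bromo-3-[(4S)-2,2-dimethyl-1,3-dioxolan-4-yl]prop-2-enoate | CCOC(=O)/C(Br)=C/[C@H]1COC(C)(C)O1 | intermediate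
8 | (2Z)-2-bromo-3-[(4S)-2,2-dimethyl-1,3-dioxolan-4-yl]prop-2-en-1-ol | OC/C(Br)=C/[C@H]1COC(C)(C)O1 | intermediate
9 | (4S)-4-[(1Z)-2,3-dibromoprop-1-en-1-yl]-2,2-dimethyl-1,3-dioxolane | BrC/C(Br)=C/[C@H]1COC(C)(C)O1 | intermediate
10 | (3S,4R,5E,9Z)-2-bromo-3-[(4S)-2,2-dimethyl-1,3-dioxolan-4-yl]-10-iodo-6-methylundeca-1,5,9-trien-4-ol | C=C(Br)[C@@H]([C@H](O)/C=C(\C)CC/C=C(/C)I)[C@H]1COC(C)(C)O1 | intermediate
11 | (4S)-4-{(3S,4R,5E,9Z)-2-bromo-10-iodo-4-[(4-methoxyphenyl)methoxy]-6-methylundeca-1,5,9-trien-3-yl}-2,2-dimethyl-1,3-dioxolane | C=C(Br)[C@@H]([C@H](OCc1ccc(OC)cc1)/C=C(\C)CC/C=C(/C)I)[C@H]1COC(C)(C)O1 | intermediate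
12 | (2S,3R,4R,5E,9Z)-3-(1-bromoethenyl)-10-iodo-4-[(4-methoxyphenyl)methoxy]-6-methylundeca-5,9-diene-1,2-diol | C=C(Br)[C@@H]([C@H](OCc1ccc(OC)cc1)/C=C(\C)CC/C=C(/C)I)[C@H](O)CO | intermediate
13 | (2Z,6E,8R,9S,10S)-9-(1-bromoethenyl)-2-iodo-8-[(4-methoxyphenyl)methoxy]-6-methyl-10,11-bis[(triethylsilyl)oxy]undeca-2,6-diene | C=C(Br)[C@@H]([C@H](OCc1ccc(OC)cc1)/C=C(\C)CC/C=C(/C)I)[C@H](O[Si](CC)(CC)CC)CO[Si](CC)(CC)CC | intermediate
14 | (2S,3S,4R,5E,9Z)-3-(1-bromoethenyl)-10-iodo-4-[(4-methoxyphenyl)methoxy]-6-methyl-2-[(triethylsilyl)oxy]undeca-5,9-dienal | C=C(Br)[C@@H]([C@H](OCc1ccc(OC)cc1)/C=C(\C)CC/C=C(/C)I)[C@H](O[Si](CC)(CC)CC)C=O | intermediate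
15 | (1(10)Z,4E,6R,7S,8S,9R)-11-bromo-6-[(4-methoxybenzyl)oxy]-8-[(triethylsilyl)oxy]-12-norgermacra-1(10),4,11(13)-trien-9-ol (6α-ether, 8β-silyloxy, 9β-OH) | C=C(Br)[C@H]1[C@H](OCc2ccc(OC)cc2)/C=C(\C)CC/C=C(/C)[C@@H](O)[C@H]1O[Si](CC)(CC)CC | intermediate
16 | (1(10)Z,4E,6R,7S,8S,9R)-11-bromo-9-[(tert-butyldimethylsilyl)oxy]-6-[(4-methoxybenzyl)oxy]-8-[(triethylsilyl)oxy]-12-norgermacra-1(10),4,11(13)-triene | C=C(Br)[C@H]1[C@H](OCc2ccc(OC)cc2)/C=C(\C)CC/C=C(/C)[C@@H](O[Si](C)(C)C(C)(C)C)[C@H]1O[Si](CC)(CC)CC | intermediate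
17 | (1(10)Z,4E,6R,7S,8S,9R)-11-bromo-9-[(tert-butyldimethylsilyl)oxy]-8-[(triethylsilyl)oxy]-12-norgermacra-1(10),4,11(13)-trien-6-ol (6α-OH) | C=C(Br)[C@H]1[C@H](O)/C=C(\C)CC/C=C(/C)[C@@H](O[Si](C)(C)C(C)(C)C)[C@H]1O[Si](CC)(CC)CC | intermediate
18 | (1(10)Z,4E,6S,7R,8S,9R)-11-bromo-9-[(tert-butyldimethylsilyl)oxy]-6-chloro-8-[(triethylsilyl)oxy]-12-norgermacra-1(10),4,11(13)-triene (6β-Cl) | C=C(Br)[C@H]1[C@@H](Cl)/C=C(\C)CC/C=C(/C)[C@@H](O[Si](C)(C)C(C)(C)C)[C@H]1O[Si](CC)(CC)CC | intermediate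
19 | 11-lithio analogue of 18 (6β-chloro-11-lithio-12-norgermacratriene, silyl ethers as in 18) | C=C([Li])[C@H]1[C@@H](Cl)/C=C(\C)CC/C=C(/C)[C@@H](O[Si](C)(C)C(C)(C)C)[C@H]1O[Si](CC)(CC)CC | intermediate (not isolated)
20 | lithium (1(10)Z,4E)-9β-[(tert-butyldimethylsilyl)oxy]-6β-chloro-8β-[(triethylsilyl)oxy]germacra-1(10),4,11(13)-trien-12-oate | C=C(C(=O)[O-])[C@H]1[C@@H](Cl)/C=C(\C)CC/C=C(/C)[C@@H](O[Si](C)(C)C(C)(C)C)[C@H]1O[Si](CC)(CC)CC.[Li+] | intermediate (not isolated)
21 | (1(10)Z,4E,6R,7S,8S,9R)-9-[(tert-butyldimethylsilyl)oxy]-8-[(triethylsilyl)oxy]germacra-1(10),4,11(13)-trien-12,6-olide (6α-O, 7α-H, 8β, 9β) | C=C1C(=O)O[C@@H]2/C=C(\C)CC/C=C(/C)[C@@H](O[Si](C)(C)C(C)(C)C)[C@@H](O[Si](CC)(CC)CC)[C@@H]12 | intermediate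
22 | (1(10)Z,4E,6R,7R,8S,9R)-9-[(tert-butyldimethylsilyl)oxy]-8-hydroxygermacra-1(10),4,11(13)-trien-12,6-olide | C=C1C(=O)O[C@@H]2/C=C(\C)CC/C=C(/C)[C@@H](O[Si](C)(C)C(C)(C)C)[C@@H](O)[C@@H]12 | intermediate
23 | 3-methylbut-3-en-1-ol | C=C(C)CCO | starting material
24 | 2-[(2R)-2-methyloxiran-2-yl]ethan-1-ol | OCC[C@]1(C)CO1 | intermediate
25 | [(2R)-2-methyloxiran-2-yl]acetic acid | OC(=O)C[C@]1(C)CO1 | intermediate
26 | (1(10)Z,4E,6R,7S,8S,9R)-9-[(tert-butyldimethylsilyl)oxy]-8-{[(2R)-2-methyloxiran-2-yl]acetoxy}germacra-1(10),4,11(13)-trien-12,6-olide | C=C1C(=O)O[C@@H]2/C=C(\C)CC/C=C(/C)[C@@H](O[Si](C)(C)C(C)(C)C)[C@@H](OC(=O)C[C@]3(C)CO3)[C@@H]12 | intermediate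
27 | (1(10)Z,4E,6R,7S,8S,9R)-9-hydroxy-8-{[(2R)-2-methyloxiran-2-yl]acetoxy}germacra-1(10),4,11(13)-trien-12,6-olide (CNP0284481.1) | C=C1C(=O)O[C@@H]2/C=C(\C)CC/C=C(/C)[C@@H](O)[C@@H](OC(=O)C[C@]3(C)CO3)[C@@H]12 | target

**Step count and risks**

Total step count: 22. Longest linear sequence: 17 steps (steps 1–4, 8–18, 21 and 22).

Steps most likely to fail:

1. Step 17 (key step). The organolithium, either tert-butyllithium or the new alkenyllithium, may alkylate or eliminate the secondary allylic chloride before carboxylation, or the lithium carboxylate may close too slowly. The fallback sets out from alcohol 17 and abandons the chloride. Excess t-BuLi (THF, −78 °C) followed by CO2 and a mildly acidic work-up should give (1(10)Z,4E)-9β-[(tert-butyldimethylsilyl)oxy]-6α-hydroxy-8β-[(triethylsilyl)oxy]germacra-1(10),4,11(13)-trien-12-oic acid F1. This hydroxy acid is then closed through its own C6 hydroxyl by carbodiimide or acid-catalysed lactonisation (acyl–oxygen bond formation, retention at C6). The fallback returns to the route at lactone 21.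

2. Step 16. The activated allylic alcohol may ionise, which would erode the configuration at C6, transpose the chloride to C4 or give elimination. The fallback sets out from alcohol 17 and uses an acyl-transfer closure instead of a displacement. Methyl chloroformate and pyridine should give (1(10)Z,4E)-11-bromo-9β-[(tert-butyldimethylsilyl)oxy]-8β-[(triethylsilyl)oxy]-12-norgermacra-1(10),4,11(13)-trien-6α-yl methyl carbonate F2. Bromine–lithium exchange (t-BuLi, −100 °C) then lets the alkenyllithium attack the carbonate carbonyl in a Parham-type 5-exo-trig cyclisation with loss of methoxide. The fallback returns to the route at lactone 21.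

3. Step 13. Facial selectivity at C9 may be poor inside the macrocyclic transition state, on top of competing oligomerisation. The fallback sets out from aldehyde 14 and sets C9 by reagent control. The cyclisation is run as described and the 9α-epimer, (1(10)Z,4E)-11-bromo-6α-[(4-methoxybenzyl)oxy]-8β-[(triethylsilyl)oxy]-12-norgermacra-1(10),4,11(13)-trien-9α-ol F3, is carried on together with 15. Dess–Martin oxidation of the mixture should give (1(10)Z,4E)-11-bromo-6α-[(4-methoxybenzyl)oxy]-8β-[(triethylsilyl)oxy]-12-norgermacra-1(10),4,11(13)-trien-9-one F4. Corey–Bakshi–Shibata reduction of this enone with the matching oxazaborolidine antipode then gives the 9β-alcohol. The fallback returns to the route at alcohol 15.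

Further compounds
F1 | step 17 | (1(10)Z,4E)-9β-[(tert-butyldimethylsilyl)oxy]-6α-hydroxy-8β-[(triethylsilyl)oxy]germacra-1(10),4,11(13)-trien-12-oic acid | C=C(C(=O)O)[C@H]1[C@H](O)/C=C(\C)CC/C=C(/C)[C@@H](O[Si](C)(C)C(C)(C)C)[C@H]1O[Si](CC)(CC)CC
F2 | step 16 | (1(10)Z,4E)-11-bromo-9β-[(tert-butyldimethylsilyl)oxy]-8β-[(triethylsilyl)oxy]-12-norgermacra-1(10),4,11(13)-trien-6α-yl methyl carbonate | C=C(Br)[C@H]1[C@H](OC(=O)OC)/C=C(\C)CC/C=C(/C)[C@@H](O[Si](C)(C)C(C)(C)C)[C@H]1O[Si](CC)(CC)CC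
F3 | step 13 | (1(10)Z,4E)-11-bromo-6α-[(4-methoxybenzyl)oxy]-8β-[(triethylsilyl)oxy]-12-norgermacra-1(10),4,11(13)-trien-9α-ol | C=C(Br)[C@H]1[C@H](OCc2ccc(OC)cc2)/C=C(\C)CC/C=C(/C)[C@H](O)[C@H]1O[Si](CC)(CC)CC
F4 | step 13 | (1(10)Z,4E)-11-bromo-6α-[(4-methoxybenzyl)oxy]-8β-[(triethylsilyl)oxy]-12-norgermacra-1(10),4,11(13)-trien-9-one | C=C(Br)[C@H]1[C@H](OCc2ccc(OC)cc2)/C=C(\C)CC/C=C(/C)C(=O)[C@H]1O[Si](CC)(CC)CC
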